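**Plan**

- Retrosynthesis: ring C is opened at O1–C2 (enaminone addition–elimination). C4a–C4 and C4–C3 are then cut together so that C4 becomes carbon monoxide, leaving a ring A aryl iodide and a ring B arylacetylene.
- Enabling feature: C4a of ring A lies between the two oxygen-bearing carbons C5 and C8a. In the bis-MOM ether of 5-methoxyresorcinol this is the one carbon flanked by two identical directing ethers, so iodine can be placed there cleanly and either ortho oxygen can later become O1.
- Forward: rings A and B are bought as arenes (5-methoxyresorcinol, syringaldehyde). The iodide (2 steps) and the alkyne (4 steps) are joined with CO to the open ynone, diethylamine is added at C2, and acid then removes the MOM groups and closes ring C.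
- Stereochemistry: the target has no stereocentre. The only stereo element on the way, the enaminone double bond, disappears on ring closure.

Key step: step 7

Remark on the chemistry: the diethylamine adduct of the ynone is drawn as the E isomer expected for a tertiary push–pull enaminone; its geometry does not affect the outcome.

**Route**

Step 1
Reactants: 1 5-methoxyresorcinol (5-methoxybenzene-1,3-diol)
Product: 2 1-methoxy-3,5-bis(methoxymethoxy)benzene
Conditions: MOMCl (2.5 equiv), iPr2NEt (3 equiv), CH2Cl2, 0 °C to rt
Reagents that add atoms: chloromethyl methyl ether (MOMCl), COCCl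
Why: O-alkylation of both phenols by the reactive α-chloro ether under amine base is standard MOM protection and leaves the methyl ether untouched.

Step 2
Reactants: 2 1-methoxy-3,5-bis(methoxymethoxy)benzene
Product: 4 2-iodo-5-methoxy-1,3-bis(methoxymethoxy)benzene, via aryllithium 3 (not isolated)
Conditions: n-BuLi (1.1 equiv), THF, 0 °C; then I2, THF, −78 °C to rt
Reagents that add atoms: iodine, II
Why: In this directed ortho-metalation the two MOM ethers chelate lithium and jointly acidify the hydrogen between them, so lithiation should go to that carbon rather than to the carbons flanked by one MOM ether and the methoxy group, and iodine then traps the aryllithium at the same carbon.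

Step 3
Reactants: 5 syringaldehyde (4-hydroxy-3,5-dimethoxybenzaldehyde)
Product: 6 2-bromo-4-hydroxy-3,5-dimethoxybenzaldehyde
Conditions: Br2 (1.05 equiv), NaOAc, AcOH, rt
Reagents that add atoms: bromine, BrBr
Why: Electrophilic aromatic bromination can only enter the two equivalent open positions, each ortho to one methoxy group and para to the other, as in the known second bromination of 5-bromovanillin next to the formyl group, and the acetate buffer takes up HBr.

Step 4
Reactants: 6 2-bromo-4-hydroxy-3,5-dimethoxybenzaldehyde
Product: 7 4-hydroxy-2,3,5-trimethoxybenzaldehyde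
Conditions: NaOMe (5 equiv), CuBr (20 mol%), DMF/MeOH, 110 °C; then aq. HCl
Reagents that add atoms: sodium methoxide, C[O-].[Na+]
Why: Copper-catalysed Ullmann-type methoxylation of bromohydroxybenzaldehydes is well known; the substrate reacts as its phenoxide, which shields the para aldehyde from methoxide, and the ortho formyl group assists the displacement.

Step 5
Reactants: 7 4-hydroxy-2,3,5-trimethoxybenzaldehyde
Product: 8 2,3,5-trimethoxy-4-(methoxymethoxy)benzaldehyde
Conditions: MOMCl (1.5 equiv), iPr2NEt (2 equiv), CH2Cl2, 0 °C to rt
Reagents that add atoms: chloromethyl methyl ether (MOMCl), COCCl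
Why: The acidic, aldehyde-conjugated phenol is readily O-alkylated by the small α-chloro ether despite its two flanking methoxy groups (standard MOM protection).

Step 6
Reactants: 8 2,3,5-trimethoxy-4-(methoxymethoxy)benzaldehyde
Product: 9 1-ethynyl-2,3,5-trimethoxy-4-(methoxymethoxy)benzene
Conditions: dimethyl (1-diazo-2-oxopropyl)phosphonate (1.3 equiv), K2CO3 (2 equiv), MeOH, 0 °C to rt
Reagents that add atoms: dimethyl (1-diazo-2-oxopropyl)phosphonate, COP(=O)(OC)C(=[N+]=[N-])C(C)=O
Why: In the Ohira–Bestmann homologation, methanolysis frees the diazomethylphosphonate anion, which adds to the aldehyde, eliminates phosphate to a diazoalkene, loses N2 and rearranges by 1,2-hydrogen shift to the terminal alkyne under base mild enough for the MOM ether.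

Step 7
Reactants: 4 2-iodo-5-methoxy-1,3-bis(methoxymethoxy)benzene; 9 1-ethynyl-2,3,5-trimethoxy-4-(methoxymethoxy)benzene; 10 carbon monoxide
Product: 11 1-[4-methoxy-2,6-bis(methoxymethoxy)phenyl]-3-[2,3,5-trimethoxy-4-(methoxymethoxy)phenyl]prop-2-yn-1-one
Conditions: PdCl2(PPh3)2 (5 mol%), Et3N (3 equiv), CO (10 bar), THF, 50 °C, degassed, no copper
Reagents that add atoms: none
Why: PdCl2(PPh3)2, a divalent palladium precatalyst, is reduced in the flask to zerovalent palladium, which inserts into the C–I bond of 4; CO then inserts into the aryl–palladium bond to give an aroylpalladium iodide (C4a–C4), alkyne 9 coordinates and is deprotonated by Et3N, and reductive elimination from the aroyl(alkynyl)palladium forms C4–C3 and returns zerovalent palladium. The closest known reaction type is the copper-free carbonylative Sonogashira coupling of ortho-alkoxy aryl iodides, CO and arylacetylenes to 1,3-diarylpropynones. No ring is closed and no stereocentre is created, so ring C stays open as the ynone. The selectivity needed is carbonylative over direct alkynylation, and the substrate supplies it: the electron-rich aryl group with two ortho MOM ethers should migrate quickly onto CO, whereas direct coupling at that crowded carbon is slow, and CO pressure and the absence of copper keep alkynyl transfer from overtaking insertion. Et3N is tertiary and cannot give a stable adduct with the ynone, and the MOM and methyl ethers are inert to these conditions.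

Step 8
Reactants: 11 1-[4-methoxy-2,6-bis(methoxymethoxy)phenyl]-3-[2,3,5-trimethoxy-4-(methoxymethoxy)phenyl]prop-2-yn-1-one
Product: 12 (E)-3-(diethylamino)-1-[4-methoxy-2,6-bis(methoxymethoxy)phenyl]-3-[2,3,5-trimethoxy-4-(methoxymethoxy)phenyl]prop-2-en-1-one
Conditions: Et2NH (5 equiv), EtOH, 50 °C
Reagents that add atoms: diethylamine, CCNCC
Why: Conjugate (aza-Michael) addition of a secondary amine to an aryl ynone gives the push–pull β-aminoenone, which fixes C2 at the 1,3-dicarbonyl oxidation level so that the later O-cyclisation can only form the six-membered ring and not an aurone.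

Step 9
Reactants: 12 (E)-3-(diethylamino)-1-[4-methoxy-2,6-bis(methoxymethoxy)phenyl]-3-[2,3,5-trimethoxy-4-(methoxymethoxy)phenyl]prop-2-en-1-one
Product: 14 5-hydroxy-2-(4-hydroxy-2,3,5-trimethoxyphenyl)-7-methoxy-4H-chromen-4-one, via triphenol enaminone 13 (not isolated)
Conditions: 3 M HCl, MeOH, 60 °C
Reagents that add atoms: none
Why: Acid-catalysed acetal exchange with methanol removes all three MOM ethers, after which either freed ortho phenol of ring A adds to C2 of the protonated enaminone and diethylamine is expelled (6-endo addition–elimination, the enaminone route to chromones), forming O1–C2 while the other ortho phenol becomes the hydrogen-bonded C5 hydroxyl and the methyl ethers stay intact.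

**Compound list**

1 | 5-methoxyresorcinol (5-methoxybenzene-1,3-diol) | COc1cc(O)cc(O)c1 | starting material
2 | 1-methoxy-3,5-bis(methoxymethoxy)benzene | COCOc1cc(OC)cc(OCOC)c1 | intermediate
3 | [4-methoxy-2,6-bis(methoxymethoxy)phenyl]lithium | [Li]c1c(OCOC)cc(OC)cc1OCOC | intermediate
4 | 2-iodo-5-methoxy-1,3-bis(methoxymethoxy)benzene | COCOc1cc(OC)cc(OCOC)c1I | intermediate
5 | syringaldehyde (4-hydroxy-3,5-dimethoxybenzaldehyde) | COc1cc(C=O)cc(OC)c1O | starting material
6 | 2-bromo-4-hydroxy-3,5-dimethoxybenzaldehyde | O=Cc1cc(OC)c(O)c(OC)c1Br | intermediate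
7 | 4-hydroxy-2,3,5-trimethoxybenzaldehyde | O=Cc1cc(OC)c(O)c(OC)c1OC | intermediate
8 | 2,3,5-trimethoxy-4-(methoxymethoxy)benzaldehyde | O=Cc1cc(OC)c(OCOC)c(OC)c1OC | intermediate
9 | 1-ethynyl-2,3,5-trimethoxy-4-(methoxymethoxy)benzene | C#Cc1cc(OC)c(OCOC)c(OC)c1OC | intermediate
10 | carbon monoxide | [C-]#[O+] | starting material
11 | 1-[4-methoxy-2,6-bis(methoxymethoxy)phenyl]-3-[2,3,5-trimethoxy-4-(methoxymethoxy)phenyl]prop-2-yn-1-one | COCOc1cc(OC)cc(OCOC)c1C(=O)C#Cc1cc(OC)c(OCOC)c(OC)c1OC | intermediate
12 | (E)-3-(diethylamino)-1-[4-methoxy-2,6-bis(methoxymethoxy)phenyl]-3-[2,3,5-trimethoxy-4-(methoxymethoxy)phenyl]prop-2-en-1-one | CCN(CC)/C(=C/C(=O)c1c(OCOC)cc(OC)cc1OCOC)c1cc(OC)c(OCOC)c(OC)c1OC | intermediate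
13 | (E)-3-(diethylamino)-1-(2,6-dihydroxy-4-methoxyphenyl)-3-(4-hydroxy-2,3,5-trimethoxyphenyl)prop-2-en-1-one | CCN(CC)/C(=C/C(=O)c1c(O)cc(OC)cc1O)c1cc(OC)c(O)c(OC)c1OC | intermediate
14 | 5-hydroxy-2-(4-hydroxy-2,3,5-trimethoxyphenyl)-7-methoxy-4H-chromen-4-one | COc1cc(O)c2c(=O)cc(-c3cc(OC)c(O)c(OC)c3OC)oc2c1 | target

**Summary**

Total step count: 9.
Longest linear sequence: 7 steps (steps 3, 4, 5, 6, 7, 8 and 9, from syringaldehyde 5 to 14).

**Steps most likely to fail**

Step 7. CO insertion may fail to keep ahead of direct alkynylation, or oxidative addition at the doubly flanked C–I bond may be slow enough for alkyne oligomerisation to take over. The carbonyl carbon would then be brought in as a formyl group instead of as CO. The fallback sets out from 2 (with alkyne 9) and returns at 11. Lithiation of 2 as in step 2 (n-BuLi, THF, 0 °C) followed by DMF should give 4-methoxy-2,6-bis(methoxymethoxy)benzaldehyde F1. The lithium acetylide of 9 (n-BuLi, THF, −78 °C) should add to it to give racemic 1-[4-methoxy-2,6-bis(methoxymethoxy)phenyl]-3-[2,3,5-trimethoxy-4-(methoxymethoxy)phenyl]prop-2-yn-1-ol F2. MnO2 in CH2Cl2 at rt should oxidise this benzylic, propargylic alcohol to ynone 11, and the route resumes at step 8.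

Step 4. The copper-mediated displacement may stall at the doubly ortho-substituted C–Br bond, or be overtaken by reductive loss of bromine or base-induced breakdown of the aldehyde at the temperature required. The C2 oxygen would then be installed through boron. The fallback sets out from 6 and returns at 8. MOM protection of 6 (MOMCl, iPr2NEt, CH2Cl2) should give 2-bromo-3,5-dimethoxy-4-(methoxymethoxy)benzaldehyde F3. Miyaura borylation (B2pin2, PdCl2(dppf), KOAc, dioxane, 90 °C) should give 3,5-dimethoxy-4-(methoxymethoxy)-2-(4,4,5,5-tetramethyl-1,3,2-dioxaborolan-2-yl)benzaldehyde F4. Mild oxidation of the C–B bond (NaBO3·4H2O, THF/water, rt) should give 2-hydroxy-3,5-dimethoxy-4-(methoxymethoxy)benzaldehyde F5. O-Methylation (MeI, K2CO3, DMF, rt) should then deliver 8, and the route resumes at step 6.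

Step 2. Lithiation may spread to the carbons flanked by one MOM ether and the methoxy group, or remain incomplete, so that iodine is misplaced or starting material is returned. The iodine would then be introduced before protection. The fallback sets out from 1 and returns at 4. I2 and NaHCO3 in water at 0 °C, conditions that iodinate resorcinols between the two hydroxyl groups, should give 2-iodo-5-methoxybenzene-1,3-diol F6. Double MOM protection (MOMCl, iPr2NEt, CH2Cl2, 0 °C to rt) should give 4, and the route resumes at step 7.

**Further compounds**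

F1 | step 7 | 4-methoxy-2,6-bis(methoxymethoxy)benzaldehyde | COCOc1cc(OC)cc(OCOC)c1C=O
F2 | step 7 | 1-[4-methoxy-2,6-bis(methoxymethoxy)phenyl]-3-[2,3,5-trimethoxy-4-(methoxymethoxy)phenyl]prop-2-yn-1-ol (racemic) | COCOc1cc(OC)cc(OCOC)c1C(O)C#Cc1cc(OC)c(OCOC)c(OC)c1OC
F3 | step 4 | 2-bromo-3,5-dimethoxy-4-(methoxymethoxy)benzaldehyde | O=Cc1cc(OC)c(OCOC)c(OC)c1Br
F4 | step 4 | 3,5-dimethoxy-4-(methoxymethoxy)-2-(4,4,5,5-tetramethyl-1,3,2-dioxaborolan-2-yl)benzaldehyde | O=Cc1cc(OC)c(OCOC)c(OC)c1B1OC(C)(C)C(C)(C)O1
F5 | step 4 | 2-hydroxy-3,5-dimethoxy-4-(methoxymethoxy)benzaldehyde | O=Cc1cc(OC)c(OCOC)c(OC)c1O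
F6 | step 2 | 2-iodo-5-methoxybenzene-1,3-diol | COc1cc(O)c(I)c(O)c1
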